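## Retrosynthetic overview

1. Feature (rings lettered A to H along the chain, ring C in dibenzofuran numbering): ring C reads C4a (furan C–O), C4–H, C3–OH, C2–O and C1–O (the two dioxin oxygens), C9b (furan C–C). C4, C3, C2 and C1 are the four carbons of a squarate-derived 2,3-dialkoxycyclobutenone laid across C2=C3 of the ring B benzofuran.
2. Key disconnection: the C1–C9b bond, made by ring expansion of a 4-(benzofuran-2-yl)cyclobutenone, itself made by Stille coupling of the 2-stannylbenzofuran with the 4-chlorocyclobutenone from diisopropyl squarate. Isopropyl replaces methyl on the two squarate oxygens so they can be freed later beside fifteen methyl ethers.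
3. Dioxin: the free bay hydroxyl at C1 is joined first, by SNAr, to the symmetric ring D block 5-bromo-4,6-difluoroisophthalaldehyde, which fixes the dioxin orientation. The second fluoride takes the tail, both CHO groups become OH (Baeyer–Villiger), and the C2 oxygen closes on C–Br with copper.
4. Tail E to H: Ullmann homocoupling (E–F bond), SNAr plus Baeyer–Villiger (G–O–H), Ullmann ether (F–O–G), bromide to phenol.
5. Ring order: furan (step 4), ring C (step 9), dioxin (step 26). A fifteen-fold demethylation ends the route.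

Key step: step 9

Assumption: the E–F bond carries four ortho oxygen substituents and may be a stereogenic axis. The target structure defines no axial configuration, so the axis is carried as a racemate from step 17 onward.

## Route

Step 1
Reactants: 1 2-hydroxy-4,6-dimethoxybenzaldehyde; 2 bromoacetaldehyde diethyl acetal (2-bromo-1,1-diethoxyethane)
Product: 3 2-(2,2-diethoxyethoxy)-4,6-dimethoxybenzaldehyde
Conditions: K2CO3, NaI (cat.), DMF, 120 °C
Reagents that add atoms: none
Why: Williamson ether synthesis in which the phenoxide of 1 displaces the primary bromide of 2, capping the oxygen that becomes the furan oxygen and bringing in both furan carbons as a base-stable masked aldehyde.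

Step 2
Reactants: 3 2-(2,2-diethoxyethoxy)-4,6-dimethoxybenzaldehyde
Product: 5 2-(2,2-diethoxyethoxy)-4,6-dimethoxyphenol, via aryl formate 4 (not isolated)
Conditions: mCPBA, CH2Cl2, 0 °C to rt; then K2CO3 (cat.), MeOH, rt
Reagents that add atoms: mCPBA (3-chloroperoxybenzoic acid), O=C(OO)c1cccc(Cl)c1
Why: Baeyer–Villiger oxidation of a 2,4,6-trialkoxybenzaldehyde goes with aryl migration, and methanolysis of the formate frees only the hindered hydroxyl between two oxygen substituents, so the two ring B catechol oxygens never have to be told apart, while the aryloxyacetaldehyde acetal is inert to the weak carboxylic acid formed.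

Step 3
Reactants: 5 2-(2,2-diethoxyethoxy)-4,6-dimethoxyphenol; 6 1-iodo-3,5-dimethoxybenzene
Product: 7 1-(2,2-diethoxyethoxy)-2-(3,5-dimethoxyphenoxy)-3,5-dimethoxybenzene
Conditions: CuI (10 mol %), picolinic acid (20 mol %), K3PO4, DMSO, 90 °C, Ar
Reagents that add atoms: none
Why: Ullmann diaryl ether synthesis with the picolinic acid ligand accepts phenols with two ortho substituents, iodide 6 is unhindered with both methoxy groups meta to the reacting carbon, and the oxygen-free medium spares the easily oxidized phenol 5.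

Step 4
Reactants: 7 1-(2,2-diethoxyethoxy)-2-(3,5-dimethoxyphenoxy)-3,5-dimethoxybenzene
Product: 8 7-(3,5-dimethoxyphenoxy)-4,6-dimethoxy-1-benzofuran
Conditions: sulfonic acid resin (Amberlyst-15), PhCl, 120 °C, high dilution
Reagents that add atoms: none
Why: Acid-catalysed cyclodehydration of an aryloxyacetaldehyde acetal (intramolecular Friedel–Crafts alkylation, then loss of ethanol) can close only on the single free ortho carbon of ring B, which is activated by one ortho and one para methoxy group, and dilution suppresses intermolecular attack by ring A.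

Step 5
Reactants: 8 7-(3,5-dimethoxyphenoxy)-4,6-dimethoxy-1-benzofuran
Product: 10 tributyl[7-(3,5-dimethoxyphenoxy)-4,6-dimethoxy-1-benzofuran-2-yl]stannane, via 2-lithiobenzofuran 9 (not isolated)
Conditions: n-BuLi, THF, −78 °C; then Bu3SnCl, −78 °C to rt
Reagents that add atoms: tributyltin chloride, CCCC[Sn](Cl)(CCCC)CCCC
Why: Deprotonation of benzofuran at C2, its most acidic C–H, is fast at −78 °C whereas directed ortho-metalation between methoxy groups needs higher temperature, and the lithio species is trapped by stannylation.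

Step 6
Reactants: 11 diisopropyl squarate (3,4-diisopropoxycyclobut-3-ene-1,2-dione)
Product: 12 rac-4-hydroxy-2,3-diisopropoxycyclobut-2-en-1-one
Conditions: LiAlH(OtBu)3, THF, −78 to −20 °C; then H2O
Reagents that add atoms: none
Why: Chemoselective 1,2-reduction with a bulky alkoxyaluminium hydride stops after one carbonyl because the remaining one is a vinylogous ester, and the new carbinol centre forms as a racemate that is erased in step 9.

Step 7
Reactants: 12 rac-4-hydroxy-2,3-diisopropoxycyclobut-2-en-1-one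
Product: 13 rac-4-chloro-2,3-diisopropoxycyclobut-2-en-1-one
Conditions: 1-chloro-N,N,2-trimethylprop-1-en-1-amine, CH2Cl2, 0 °C; short silica plug, used at once
Reagents that add atoms: 1-chloro-N,N,2-trimethylprop-1-en-1-amine, CC(C)=C(Cl)N(C)C
Why: Deoxychlorination of an alcohol with an alpha-chloroenamine runs under neutral, acid-free conditions through an alkoxyiminium chloride, which avoids acid-triggered ionization at C4, and the centre stays racemic.

Step 8
Reactants: 10 tributyl[7-(3,5-dimethoxyphenoxy)-4,6-dimethoxy-1-benzofuran-2-yl]stannane; 13 rac-4-chloro-2,3-diisopropoxycyclobut-2-en-1-one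
Product: 14 rac-4-[7-(3,5-dimethoxyphenoxy)-4,6-dimethoxy-1-benzofuran-2-yl]-2,3-diisopropoxycyclobut-2-en-1-one
Conditions: PdCl2(PhCN)2 (5 mol %), tri(2-furyl)phosphine (10 mol %), THF, 50 °C
Reagents that add atoms: none
Why: Stille coupling of a 4-chlorocyclobutenone, in which the allylic alpha-keto C–Cl bond adds to zerovalent palladium, the weakly donating furylphosphine speeds transmetalation, bond formation takes the less substituted C4 terminus, and 50 °C stays below the ring-opening temperature of 14, whose C4 centre is racemic.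

Step 9
Reactants: 14 rac-4-[7-(3,5-dimethoxyphenoxy)-4,6-dimethoxy-1-benzofuran-2-yl]-2,3-diisopropoxycyclobut-2-en-1-one
Product: 17 6-(3,5-dimethoxyphenoxy)-7,9-dimethoxy-2,3-diisopropoxydibenzo[b,d]furan-1-ol, via vinylketene 15 (not isolated), via cyclohexadienone 16 (not isolated)
Conditions: toluene (0.01 M, degassed), 110 °C, Ar
Reagents that add atoms: none
Why: Heating breaks the C1–C4 bond of the strained cyclobutenone in a conrotatory four-electron electrocyclic opening to vinylketene 15, and because this opening is reversible, the geometric isomer whose benzofuranyl group points away from the ketene returns to 14 and is funnelled through the productive isomer. In 15 the ketene C=C, the enol ether C=C and the benzofuran C2=C3 bond make up a hexatriene, and a disrotatory six-electron electrocyclization joins the ketene carbon to benzofuran C3 (six-membered carbocycle, pericyclic closure, one new C–C bond) to give dienone 16. A proton shift from the former benzofuran C3 to oxygen restores aromaticity and makes the sequence irreversible. The closest known reaction type is the thermal benzannulation of 4-aryl and 4-heteroaryl cyclobutenones, 2-furyl and 2-benzofuranyl cases included, to fused phenols. No stereocentre remains, since the racemic C4 centre of 14 becomes the aromatic C4–H and the sp3 centre of 16 is lost on enolization. Site selectivity follows from connectivity, because O1 occupies the other flank of benzofuran C2, the three new oxygens come out distinct (free hydroxyl at bay C1, isopropyl ethers at C2 and C3), and high dilution keeps the ketene from dimerizing or acylating the product while it closes against the peri C9 methoxy group.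

Step 10
Reactants: 18 5-bromo-2,4-difluorobenzaldehyde
Product: 19 2-(5-bromo-2,4-difluorophenyl)-1,3-dioxolane
Conditions: HOCH2CH2OH, TsOH (cat.), toluene, reflux, azeotropic removal of water
Reagents that add atoms: ethylene glycol, OCCO
Why: Acid-catalysed acetalization masks the aldehyde against the Grignard reagent of the next step.

Step 11
Reactants: 19 2-(5-bromo-2,4-difluorophenyl)-1,3-dioxolane
Product: 22 4,6-difluorobenzene-1,3-dicarbaldehyde, via arylmagnesium chloride 20 (not isolated), via acetal aldehyde 21 (not isolated)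
Conditions: iPrMgCl·LiCl, THF, −15 °C; DMF; then 2 M HCl, rt
Reagents that add atoms: DMF (N,N-dimethylformamide), CN(C)C=O; water, O
Why: Bromine–magnesium exchange is fast on this fluorine-activated bromide and the ortho-fluoro arylmagnesium is stable at −15 °C, formylation with DMF (Bouveault aldehyde synthesis) follows, and the acidic work-up hydrolyses the dioxolane.

Step 12
Reactants: 22 4,6-difluorobenzene-1,3-dicarbaldehyde
Product: 23 5-bromo-4,6-difluorobenzene-1,3-dicarbaldehyde
Conditions: NBS, conc. H2SO4, 60 °C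
Reagents that add atoms: N-bromosuccinimide, O=C1CCC(=O)N1Br
Why: Electrophilic aromatic bromination in sulfuric acid, the standard method for deactivated arenes, is steered to C5 because that carbon is meta to both formyl groups and ortho to both fluorines, whereas C2 lies ortho to both formyl groups.

Step 13
Reactants: 24 1-fluoro-3,5-dimethoxybenzene
Product: 26 2-fluoro-4,6-dimethoxybenzaldehyde, via aryl iminium salt 25 (not isolated)
Conditions: POCl3, DMF, 0 to 70 °C; then H2O
Reagents that add atoms: DMF (N,N-dimethylformamide), CN(C)C=O; water, O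
Why: Vilsmeier–Haack formylation should favour C2, which is para to one methoxy group, ortho to the other and next to the small fluorine, over the carbon wedged between the two methoxy groups, and the minor isomer is removed by chromatography.

Step 14
Reactants: 26 2-fluoro-4,6-dimethoxybenzaldehyde; 27 2,4,6-trimethoxyphenol
Product: 28 2,4-dimethoxy-6-(2,4,6-trimethoxyphenoxy)benzaldehyde
Conditions: K2CO3, DMF, 130 °C, Ar
Reagents that add atoms: none
Why: Nucleophilic aromatic substitution by addition–elimination, in which the ortho formyl group stabilizes the anionic sigma adduct, both methoxy groups are meta to fluorine and so do not oppose attack, and argon protects the electron-rich phenoxide.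

Step 15
Reactants: 28 2,4-dimethoxy-6-(2,4,6-trimethoxyphenoxy)benzaldehyde
Product: 30 2,4-dimethoxy-6-(2,4,6-trimethoxyphenoxy)phenol, via aryl formate 29 (not isolated)
Conditions: mCPBA, CH2Cl2, 0 °C to rt; then K2CO3 (cat.), MeOH, rt
Reagents that add atoms: mCPBA (3-chloroperoxybenzoic acid), O=C(OO)c1cccc(Cl)c1
Why: Baeyer–Villiger oxidation with aryl migration of an aldehyde flanked by two oxygen substituents, followed by formate methanolysis, turns the activating group of step 14 into the ring G oxygen that will carry ring F.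

Step 16
Reactants: 31 1-bromo-3,5-dimethoxybenzene
Product: 32 1-bromo-2-iodo-3,5-dimethoxybenzene
Conditions: NIS, TFA (cat.), MeCN, rt
Reagents that add atoms: N-iodosuccinimide, O=C1CCC(=O)N1I
Why: Electrophilic aromatic iodination goes to C2, para to one methoxy group and ortho to the other, as is general for halogenation of 5-substituted resorcinol dimethyl ethers.

Step 17
Reactants: 32 1-bromo-2-iodo-3,5-dimethoxybenzene (two molecules)
Product: 33 rac-2,2'-dibromo-4,4',6,6'-tetramethoxy-1,1'-biphenyl
Conditions: Cu powder, DMF, 130 °C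
Reagents that add atoms: none
Why: Ullmann biaryl homocoupling takes place at the C–I bond, which reacts with copper far faster than C–Br, and gives the tetra-ortho-substituted E–F bond as a racemic axis.

Step 18
Reactants: 33 rac-2,2'-dibromo-4,4',6,6'-tetramethoxy-1,1'-biphenyl
Product: 35 rac-2-bromo-2'-iodo-4,4',6,6'-tetramethoxy-1,1'-biphenyl, via monolithiobiaryl 34 (not isolated)
Conditions: n-BuLi (1.0 equiv), THF, −78 °C; then I2
Reagents that add atoms: iodine, II
Why: Bromine–lithium exchange with one equivalent of n-BuLi at −78 °C stops after one bromine because a second exchange on the aryllithium is slower, and the iodine quench gives two halogens of different reactivity.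

Step 19
Reactants: 35 rac-2-bromo-2'-iodo-4,4',6,6'-tetramethoxy-1,1'-biphenyl; 30 2,4-dimethoxy-6-(2,4,6-trimethoxyphenoxy)phenol
Product: 36 rac-2-bromo-2'-[2,4-dimethoxy-6-(2,4,6-trimethoxyphenoxy)phenoxy]-4,4',6,6'-tetramethoxy-1,1'-biphenyl
Conditions: CuI (20 mol %), picolinic acid (40 mol %), K3PO4, DMSO, 90 °C, Ar
Reagents that add atoms: none
Why: Ullmann diaryl ether synthesis under the hindered-phenol conditions of step 3 engages only the C–I bond at 90 °C, so double coupling is excluded and the bromide is kept for step 20.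

Step 20
Reactants: 36 rac-2-bromo-2'-[2,4-dimethoxy-6-(2,4,6-trimethoxyphenoxy)phenoxy]-4,4',6,6'-tetramethoxy-1,1'-biphenyl
Product: 39 rac-2'-[2,4-dimethoxy-6-(2,4,6-trimethoxyphenoxy)phenoxy]-4,4',6,6'-tetramethoxy-1,1'-biphenyl-2-ol, via aryllithium 37 (not isolated), via lithium arylborate 38 (not isolated)
Conditions: n-BuLi, THF, −78 °C; B(OMe)3; then AcOH, 30% H2O2, 0 °C to rt
Reagents that add atoms: hydrogen peroxide, OO
Why: Bromine–lithium exchange, borylation and boronate oxidation (1,2-shift of aryl from boron to oxygen) convert a hindered aryl bromide into the phenol without a transition metal.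

Step 21
Reactants: 17 6-(3,5-dimethoxyphenoxy)-7,9-dimethoxy-2,3-diisopropoxydibenzo[b,d]furan-1-ol; 23 5-bromo-4,6-difluorobenzene-1,3-dicarbaldehyde (3 equiv)
Product: 40 5-bromo-4-fluoro-6-{[6-(3,5-dimethoxyphenoxy)-7,9-dimethoxy-2,3-diisopropoxydibenzo[b,d]furan-1-yl]oxy}benzene-1,3-dicarbaldehyde
Conditions: Cs2CO3, DMF, 0 °C to rt, Ar
Reagents that add atoms: none
Why: Nucleophilic aromatic substitution in which each fluorine of 23 is ortho to one formyl group and para to the other while bromine is meta to both, so the only free hydroxyl of 17 takes one of two equivalent C–F carbons, and the new aryloxy donor together with the excess of 23 holds the reaction at monosubstitution.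

Step 22
Reactants: 40 the aryl fluoride of step 21; 39 rac-2'-[2,4-dimethoxy-6-(2,4,6-trimethoxyphenoxy)phenoxy]-4,4',6,6'-tetramethoxy-1,1'-biphenyl-2-ol
Product: 41 eight-ring dialdehyde: 5-bromobenzene-1,3-dicarbaldehyde carrying at C4 the dibenzofuran-1-yloxy group of 17 and at C6 the biphenyl-2-yloxy group of 39
Conditions: Cs2CO3, DMF, 50 °C, Ar
Reagents that add atoms: none
Why: Second nucleophilic aromatic substitution, in which the remaining fluoride is still ortho and para to formyl groups and is a far better leaving group than the aryloxide already present, and the less hindered phenol 39 is reserved for this less reactive electrophile.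

Step 23
Reactants: 41 eight-ring dialdehyde
Product: 43 eight-ring resorcinol (both CHO groups of 41 replaced by OH), via bis-formate 42 (not isolated)
Conditions: mCPBA (excess), CH2Cl2, 0 °C to rt; then K2CO3 (cat.), MeOH, rt
Reagents that add atoms: mCPBA (3-chloroperoxybenzoic acid), O=C(OO)c1cccc(Cl)c1
Why: Twofold Baeyer–Villiger oxidation with aryl migration is favoured because each formyl group has one aryloxy group ortho and one para, and with formate methanolysis it installs both ring D hydroxyls and removes the activation that could permit a Smiles rearrangement of the ring C to ring D ether.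

Step 24
Reactants: 43 eight-ring resorcinol
Product: 44 eight-ring bromide with ring D as dimethyl ether (fifteen OMe, two OiPr)
Conditions: MeI, K2CO3, acetone, reflux
Reagents that add atoms: iodomethane, CI
Why: Williamson methylation caps the two ring D phenols so that only ring C oxygens are free in the copper step.

Step 25
Reactants: 44 eight-ring bromide with two isopropyl ethers
Product: 45 eight-ring bromide with free hydroxyls at C2 and C3 of ring C
Conditions: BCl3, CH2Cl2, −78 to 0 °C; then H2O
Reagents that add atoms: none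
Why: Lewis acid dealkylation with BCl3 cleaves secondary alkyl aryl ethers through a carbocation-like pathway at temperatures at which aryl methyl ethers, diaryl ethers and the aryl bromide persist.

Step 26
Reactants: 45 eight-ring bromide with free hydroxyls at C2 and C3 of ring C
Product: 46 pentadeca-O-methyl ether of the target (dioxin closed, ring C hydroxyl free)
Conditions: CuI (50 mol %), picolinic acid (1 equiv), K3PO4, DMSO (0.005 M), 100 °C, Ar
Reagents that add atoms: none
Why: Intramolecular Ullmann ether synthesis in which the C2 phenoxide sits next to the ether that carries the ortho bromide, so only the six-membered dioxin can form, the now electron-rich ring D cannot undergo Smiles scrambling, and catechols are competent partners in copper-mediated dioxin formation.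

Step 27
Reactants: 46 pentadeca-O-methyl ether of the target
Product: 47 CNP0192765.0 (target)
Conditions: BBr3 (excess), CH2Cl2, −78 °C to rt; then H2O; Sephadex LH-20 under Ar
Reagents that add atoms: none
Why: Exhaustive BBr3 demethylation cleaves aryl methyl ethers by bromide attack on the boron-activated methyl group and leaves the diaryl ethers, the furan and the dioxin untouched.

## Compound list

1 | 2-hydroxy-4,6-dimethoxybenzaldehyde | COc1cc(O)c(C=O)c(OC)c1 | starting material
2 | bromoacetaldehyde diethyl acetal | CCOC(CBr)OCC | starting material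
3 | 2-(2,2-diethoxyethoxy)-4,6-dimethoxybenzaldehyde | CCOC(COc1cc(OC)cc(OC)c1C=O)OCC | intermediate
4 | 2-(2,2-diethoxyethoxy)-4,6-dimethoxyphenyl formate | CCOC(COc1cc(OC)cc(OC)c1OC=O)OCC | intermediate
5 | 2-(2,2-diethoxyethoxy)-4,6-dimethoxyphenol | CCOC(COc1cc(OC)cc(OC)c1O)OCC | intermediate
6 | 1-iodo-3,5-dimethoxybenzene | COc1cc(I)cc(OC)c1 | starting material
7 | 1-(2,2-diethoxyethoxy)-2-(3,5-dimethoxyphenoxy)-3,5-dimethoxybenzene | CCOC(COc1cc(OC)cc(OC)c1Oc1cc(OC)cc(OC)c1)OCC | intermediate
8 | 7-(3,5-dimethoxyphenoxy)-4,6-dimethoxy-1-benzofuran | COc1cc(OC)cc(Oc2c(OC)cc(OC)c3ccoc23)c1 | intermediate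
9 | [7-(3,5-dimethoxyphenoxy)-4,6-dimethoxy-1-benzofuran-2-yl]lithium | [Li]c1cc2c(OC)cc(OC)c(Oc3cc(OC)cc(OC)c3)c2o1 | intermediate
10 | tributyl[7-(3,5-dimethoxyphenoxy)-4,6-dimethoxy-1-benzofuran-2-yl]stannane | CCCC[Sn](CCCC)(CCCC)c1cc2c(OC)cc(OC)c(Oc3cc(OC)cc(OC)c3)c2o1 | intermediate
11 | diisopropyl squarate | CC(C)OC1=C(OC(C)C)C(=O)C1=O | starting material
12 | rac-4-hydroxy-2,3-diisopropoxycyclobut-2-en-1-one | O=C1C(OC(C)C)=C(OC(C)C)C1O | intermediate
13 | rac-4-chloro-2,3-diisopropoxycyclobut-2-en-1-one | O=C1C(OC(C)C)=C(OC(C)C)C1Cl | intermediate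
14 | rac-4-[7-(3,5-dimethoxyphenoxy)-4,6-dimethoxy-1-benzofuran-2-yl]-2,3-diisopropoxycyclobut-2-en-1-one | O=C1C(OC(C)C)=C(OC(C)C)C1c1cc2c(OC)cc(OC)c(Oc3cc(OC)cc(OC)c3)c2o1 | intermediate
15 | vinylketene, 4-(benzofuran-2-yl)-2,3-diisopropoxybuta-1,3-dien-1-one with the benzofuranyl group cis to the ketene-bearing carbon | O=C=C(OC(C)C)/C(OC(C)C)=C\c1cc2c(OC)cc(OC)c(Oc3cc(OC)cc(OC)c3)c2o1 | intermediate
16 | cyclohexadienone (keto tautomer of 17, sp3 C–H at C9b, racemic) | O=C1C(OC(C)C)=C(OC(C)C)C=C2Oc3c(Oc4cc(OC)cc(OC)c4)c(OC)cc(OC)c3C12 | intermediate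
17 | 6-(3,5-dimethoxyphenoxy)-7,9-dimethoxy-2,3-diisopropoxydibenzo[b,d]furan-1-ol | COc1cc(OC)cc(Oc2c(OC)cc(OC)c3c2oc2cc(OC(C)C)c(OC(C)C)c(O)c23)c1 | intermediate
18 | 5-bromo-2,4-difluorobenzaldehyde | O=Cc1cc(Br)c(F)cc1F | starting material
19 | 2-(5-bromo-2,4-difluorophenyl)-1,3-dioxolane | Fc1cc(F)c(C2OCCO2)cc1Br | intermediate
20 | [5-(1,3-dioxolan-2-yl)-2,4-difluorophenyl]magnesium chloride | Fc1cc(F)c(C2OCCO2)cc1[Mg]Cl | intermediate
21 | 5-(1,3-dioxolan-2-yl)-2,4-difluorobenzaldehyde | Fc1cc(F)c(C2OCCO2)cc1C=O | intermediate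
22 | 4,6-difluorobenzene-1,3-dicarbaldehyde | O=Cc1cc(C=O)c(F)cc1F | intermediate
23 | 5-bromo-4,6-difluorobenzene-1,3-dicarbaldehyde | O=Cc1cc(C=O)c(F)c(Br)c1F | intermediate
24 | 1-fluoro-3,5-dimethoxybenzene | COc1cc(F)cc(OC)c1 | starting material
25 | (2-fluoro-4,6-dimethoxybenzylidene)dimethyliminium dichlorophosphate | COc1cc(F)c(C=[N+](C)C)c(OC)c1.[O-]P(Cl)(Cl)=O | intermediate
26 | 2-fluoro-4,6-dimethoxybenzaldehyde | COc1cc(F)c(C=O)c(OC)c1 | intermediate
27 | 2,4,6-trimethoxyphenol | COc1cc(OC)c(O)c(OC)c1 | starting material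
28 | 2,4-dimethoxy-6-(2,4,6-trimethoxyphenoxy)benzaldehyde | COc1cc(OC)c(C=O)c(Oc2c(OC)cc(OC)cc2OC)c1 | intermediate
29 | 2,4-dimethoxy-6-(2,4,6-trimethoxyphenoxy)phenyl formate | COc1cc(OC)c(OC=O)c(Oc2c(OC)cc(OC)cc2OC)c1 | intermediate
30 | 2,4-dimethoxy-6-(2,4,6-trimethoxyphenoxy)phenol | COc1cc(OC)c(O)c(Oc2c(OC)cc(OC)cc2OC)c1 | intermediate
31 | 1-bromo-3,5-dimethoxybenzene | COc1cc(Br)cc(OC)c1 | starting material
32 | 1-bromo-2-iodo-3,5-dimethoxybenzene | COc1cc(Br)c(I)c(OC)c1 | intermediate
33 | rac-2,2'-dibromo-4,4',6,6'-tetramethoxy-1,1'-biphenyl | COc1cc(Br)c(-c2c(Br)cc(OC)cc2OC)c(OC)c1 | intermediate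
34 | (2'-bromo-4,4',6,6'-tetramethoxybiphenyl-2-yl)lithium | COc1cc(Br)c(-c2c([Li])cc(OC)cc2OC)c(OC)c1 | intermediate
35 | rac-2-bromo-2'-iodo-4,4',6,6'-tetramethoxy-1,1'-biphenyl | COc1cc(Br)c(-c2c(I)cc(OC)cc2OC)c(OC)c1 | intermediate
36 | rac-2-bromo-2'-[2,4-dimethoxy-6-(2,4,6-trimethoxyphenoxy)phenoxy]-4,4',6,6'-tetramethoxy-1,1'-biphenyl | Brc1cc(OC)cc(OC)c1-c1c(OC)cc(OC)cc1Oc1c(OC)cc(OC)cc1Oc1c(OC)cc(OC)cc1OC | intermediate
37 | aryllithium from 36 (Li in place of Br) | [Li]c1cc(OC)cc(OC)c1-c1c(OC)cc(OC)cc1Oc1c(OC)cc(OC)cc1Oc1c(OC)cc(OC)cc1OC | intermediate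
38 | lithium aryl(trimethoxy)borate from 37 | [Li+].CO[B-](OC)(OC)c1cc(OC)cc(OC)c1-c1c(OC)cc(OC)cc1Oc1c(OC)cc(OC)cc1Oc1c(OC)cc(OC)cc1OC | intermediate
39 | rac-2'-[2,4-dimethoxy-6-(2,4,6-trimethoxyphenoxy)phenoxy]-4,4',6,6'-tetramethoxy-1,1'-biphenyl-2-ol | Oc1cc(OC)cc(OC)c1-c1c(OC)cc(OC)cc1Oc1c(OC)cc(OC)cc1Oc1c(OC)cc(OC)cc1OC | intermediate
40 | 5-bromo-4-fluoro-6-{[6-(3,5-dimethoxyphenoxy)-7,9-dimethoxy-2,3-diisopropoxydibenzo[b,d]furan-1-yl]oxy}benzene-1,3-dicarbaldehyde | COc1cc(OC)cc(Oc2c(OC)cc(OC)c3c2oc2cc(OC(C)C)c(OC(C)C)c(Oc4c(C=O)cc(C=O)c(F)c4Br)c23)c1 | intermediate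
41 | eight-ring dialdehyde (5-bromobenzene-1,3-dicarbaldehyde with the aryloxy group of 17 at C4 and that of 39 at C6), racemic axis | COc1cc(OC)cc(Oc2c(OC)cc(OC)c3c2oc2cc(OC(C)C)c(OC(C)C)c(Oc4c(C=O)cc(C=O)c(Oc5cc(OC)cc(OC)c5-c5c(OC)cc(OC)cc5Oc5c(OC)cc(OC)cc5Oc5c(OC)cc(OC)cc5OC)c4Br)c23)c1 | intermediate
42 | eight-ring bis-formate (both CHO of 41 as OCHO) | COc1cc(OC)cc(Oc2c(OC)cc(OC)c3c2oc2cc(OC(C)C)c(OC(C)C)c(Oc4c(OC=O)cc(OC=O)c(Oc5cc(OC)cc(OC)c5-c5c(OC)cc(OC)cc5Oc5c(OC)cc(OC)cc5Oc5c(OC)cc(OC)cc5OC)c4Br)c23)c1 | intermediate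
43 | eight-ring resorcinol (both CHO of 41 as OH) | COc1cc(OC)cc(Oc2c(OC)cc(OC)c3c2oc2cc(OC(C)C)c(OC(C)C)c(Oc4c(O)cc(O)c(Oc5cc(OC)cc(OC)c5-c5c(OC)cc(OC)cc5Oc5c(OC)cc(OC)cc5Oc5c(OC)cc(OC)cc5OC)c4Br)c23)c1 | intermediate
44 | eight-ring bromide, ring D dimethyl ether, ring C diisopropyl ether | COc1cc(OC)cc(Oc2c(OC)cc(OC)c3c2oc2cc(OC(C)C)c(OC(C)C)c(Oc4c(OC)cc(OC)c(Oc5cc(OC)cc(OC)c5-c5c(OC)cc(OC)cc5Oc5c(OC)cc(OC)cc5Oc5c(OC)cc(OC)cc5OC)c4Br)c23)c1 | intermediate
45 | eight-ring bromide with free hydroxyls at C2 and C3 of ring C | COc1cc(OC)cc(Oc2c(OC)cc(OC)c3c2oc2cc(O)c(O)c(Oc4c(OC)cc(OC)c(Oc5cc(OC)cc(OC)c5-c5c(OC)cc(OC)cc5Oc5c(OC)cc(OC)cc5Oc5c(OC)cc(OC)cc5OC)c4Br)c23)c1 | intermediate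
46 | pentadeca-O-methyl ether of the target (only the ring C hydroxyl free) | COc1cc(OC)cc(Oc2c(OC)cc(OC)c3c2oc2cc(O)c4c(c23)Oc2c(OC)cc(OC)c(Oc3cc(OC)cc(OC)c3-c3c(OC)cc(OC)cc3Oc3c(OC)cc(OC)cc3Oc3c(OC)cc(OC)cc3OC)c2O4)c1 | intermediate
47 | CNP0192765.0 | Oc1cc(O)cc(Oc2c(O)cc(O)c3c2oc2cc(O)c4c(c23)Oc2c(O)cc(O)c(Oc3cc(O)cc(O)c3-c3c(O)cc(O)cc3Oc3c(O)cc(O)cc3Oc3c(O)cc(O)cc3O)c2O4)c1 | target

## Step count and risks

Total step count: 27.
Longest linear sequence: 14 steps (steps 1–5, 8, 9 and 21–27, from compound 1).

**Step 7 (step 8 depends on it).**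
- What may go wrong: the C4–Cl bond may ionize with help from the C2 isopropoxy oxygen, and the ion pair may then lose its isopropyl group. The chloride would drain away during preparation, filtration or coupling.
- Fallback: it sets out from 8 and 11 and comes back at 17.
- Compound 8 is lithiated as in step 5 and added to squarate 11 (THF, −78 °C). This 1,2-addition needs no leaving group at C4 and gives rac-4-[7-(3,5-dimethoxyphenoxy)-4,6-dimethoxy-1-benzofuran-2-yl]-4-hydroxy-2,3-diisopropoxycyclobut-2-en-1-one F1.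
- Heating in degassed toluene triggers the same ring opening and closure, now with the hydroxyl turning outward. It gives 6-(3,5-dimethoxyphenoxy)-7,9-dimethoxy-2,3-diisopropoxydibenzo[b,d]furan-1,4-diol F2, which is kept under argon.
- The open C4 hydroxyl is sulfonylated in preference to the crowded, hydrogen-bonded bay hydroxyl (PhNTf2, K2CO3, DMF, 0 °C) to give the C4 monotriflate F3.
- Transfer hydrogenolysis (Pd(OAc)2, 1,3-bis(diphenylphosphino)propane, HCO2H, Et3N, DMF, 70 °C) removes the extra oxygen and gives 17.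

**Step 19.**
- What may go wrong: exchange and bond formation at copper may be slow because the phenol has two ortho substituents and the iodide has a bulky ortho aryl group. Hydrodeiodination and oxidation of the phenoxide could then overtake the coupling.
- Fallback: it sets out from 35 and comes back at 36.
- The aryl iodide is oxidized (mCPBA, TsOH·H2O, MeCN) and the trivalent iodine species is captured with 1,3,5-trimethoxybenzene. This gives (2'-bromo-4,4',6,6'-tetramethoxybiphenyl-2-yl)(2,4,6-trimethoxyphenyl)iodonium tosylate F4.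
- The potassium phenoxide of 30 (KOtBu, toluene, rt to 60 °C) is then arylated without metal by ligand coupling at iodine. The very electron-rich trimethoxyphenyl group stays on iodine, and the product is 36.

**Step 27.**
- What may go wrong: cleavage of fifteen ethers may stop short, and the free polyphenol may degrade oxidatively during chromatography.
- Fallback: it sets out from 46 and comes back at 47.
- The crude product of the BBr3 treatment is not purified but acetylated at once (Ac2O, pyridine) to the hexadecaacetate of the target F5. This is stable to air and silica gel and can be separated from partly methylated material.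
- Acidic methanolysis (AcCl cat., MeOH, Ar, rt to 40 °C) then releases 47 without passing through oxidizable phenoxides.

Further compounds
F1 | step 7 | rac-4-[7-(3,5-dimethoxyphenoxy)-4,6-dimethoxy-1-benzofuran-2-yl]-4-hydroxy-2,3-diisopropoxycyclobut-2-en-1-one | O=C1C(OC(C)C)=C(OC(C)C)C1(O)c1cc2c(OC)cc(OC)c(Oc3cc(OC)cc(OC)c3)c2o1
F2 | step 7 | 6-(3,5-dimethoxyphenoxy)-7,9-dimethoxy-2,3-diisopropoxydibenzo[b,d]furan-1,4-diol | COc1cc(OC)cc(Oc2c(OC)cc(OC)c3c2oc2c(O)c(OC(C)C)c(OC(C)C)c(O)c23)c1
F3 | step 7 | 6-(3,5-dimethoxyphenoxy)-1-hydroxy-7,9-dimethoxy-2,3-diisopropoxydibenzo[b,d]furan-4-yl trifluoromethanesulfonate | COc1cc(OC)cc(Oc2c(OC)cc(OC)c3c2oc2c(OS(=O)(=O)C(F)(F)F)c(OC(C)C)c(OC(C)C)c(O)c23)c1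
F4 | step 19 | (2'-bromo-4,4',6,6'-tetramethoxybiphenyl-2-yl)(2,4,6-trimethoxyphenyl)iodonium tosylate | COc1cc(Br)c(-c2c([I+]c3c(OC)cc(OC)cc3OC)cc(OC)cc2OC)c(OC)c1.Cc1ccc(cc1)S(=O)(=O)[O-]
F5 | step 27 | hexadecaacetate of the target | CC(=O)Oc1cc(OC(C)=O)cc(Oc2c(OC(C)=O)cc(OC(C)=O)c3c2oc2cc(OC(C)=O)c4c(c23)Oc2c(OC(C)=O)cc(OC(C)=O)c(Oc3cc(OC(C)=O)cc(OC(C)=O)c3-c3c(OC(C)=O)cc(OC(C)=O)cc3Oc3c(OC(C)=O)cc(OC(C)=O)cc3Oc3c(OC(C)=O)cc(OC(C)=O)cc3OC(C)=O)c2O4)c1
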